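Its constants are invented.

Begin with one dissolved molecule of starting material: protic impurity quenches it, or it goes forward through the intermediate to target.

solid substrate 0.0020 M; protic impurity 1.00 mM; time 80 min

    solid substrate ⇌ starting material, rate k1*(cs1 - [starting material]) while solid is left; crystals form when [starting material] > cs1 (cs1 = 0.32 mM, k1 = 0.019 s⁻¹)
    starting material + protic impurity → quenched substrate (k2 = 63 M⁻¹ s⁻¹)
    intermediate → target (k3 = 4.1 s⁻¹)
    starting material ⇌ intermediate (K4 = 0.65, k4 = 0.016 s⁻¹)
    starting material → decomposition product (k5 = 5.8 × 10⁻⁵ s⁻¹)

- which holds at 80 min: what has brought the reaction to rest, or that it has not come to rest (for what has run out or reacted, a solid counts together with what of it has only dissolved) (all of the solid substrate has reacted / it is still moving / forward and back rates have come level)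
- part of the solid substrate that has turned into other species by 80 min (what has only dissolved does not count)
- target at 80 min, in percent of the solid substrate charged
- amount of target if the flask were left three thousand times as long, in percent of the solid substrate charged

- given per volume of solution although it is solid: solid substrate
- at the start none of the solid substrate is in solution
- what has only dissolved of solid substrate counts as not reacted
- the reaction counts as stopped when no species that holds the solid substrate changes by six tenths of a point or more over the second half of the time
- run time (flask): 80 min

The intermediate returns at 0.0246 s⁻¹, far slower than it goes on at 4.1 s⁻¹, and decomposition is far slower than the forward step. So I count each forward step as target. The two paths then share the factor c(starting material), and it cancels from their ratio. What stays frozen is the crossover concentration c*, the level of protic impurity at which both paths run equally fast, 0.254 mM, a selectivity factor that carries a unit. Summing the ratio gives: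

c(target) = c* · ln[charge of protic impurity / c(protic impurity)]

Now draw the curve of target. After a short rise, dissolved starting material stands near 0.0620 mM, under the solubility. Target then climbs at 0.0596 mM min⁻¹, which is 20.3% of the feed, 0.294 mM min⁻¹.

The crossing comes when c(protic impurity) falls to c*. By then the formula gives 0.348 mM of target, and 1.09 mM has dissolved and reacted, so at that starting feed I put the crossing near 3.72 min. After it, the feed sags towards 0.167 mM min⁻¹, its value at zero protic impurity. At that feed, I reckon, the remaining 0.906 mM of solid lasts until near 9.15 min, and that is the knee. Beyond it, the dissolved remainder falls by the forward step with a half-life of 0.722 min, so I commit to complete reaction, 100%.

The level comes from the balance. As a first guess, target is the charge minus the impurity, and the formula then leaves this fraction of the impurity unquenched: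

1.95%

Correcting target for it gives 51.0% at the asked time, and I expect 51.0% for the long wait.

The forecast gave all of the solid substrate has reacted, with 100%, 50.7% and 50.7%, holding that “Selectivity is independent of the dissolution rate”. The simulation gives all of the solid substrate has reacted, with 100% converted, 50.7% of target at the asked time and 50.7% after the long wait.

The quenching path is the main reason target stops near this level: with it struck out, this flask gives 99.6% against 50.7%. Through c*, the 1.8% of protic impurity left in this flask corresponds to 51.0% of target. The neighbour flask, charged with 8.0 × 10⁻⁴ M of solid substrate, keeps 42% of its protic impurity, so c* gives about 27.5% of target there, in percent of its own solid charge, and its run holds 27.4%.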